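**Strategy**

Ring C is disconnected at the bond between the ketone carbon C4 and the ring A carbon C4a. A racemic 2-aryl-3-aryloxypropanoic acid, activated as its mixed trifluoroacetic anhydride, closes the chromanone by intramolecular Friedel–Crafts acylation. The step exploits the local symmetry of ring A: O1 is para to the prenylated C6, and the two ortho carbons C4a and C8, each flanked by O1 and by O5 or O7, are equivalent, so ring closure can only give the 5,7-dioxygenated 6-prenyl pattern. Both prenyl groups are in place before the closure. The enolisable C3 stereocentre is set afterwards by dynamic kinetic transfer hydrogenation and re-oxidation, and the acetals are removed last.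

Key step: step 11

Abbreviations: MOM = methoxymethyl; prenyl = 3-methylbut-2-en-1-yl. Racemic compounds are written without stereodescriptors in their SMILES.

Assumption: C3 of the target is S (C4 > C2 > aryl > H). The (S,S)-TsDPEN ruthenium catalyst is assumed to show its usual sense (S carbinol from aryl ketones, cis product in the dynamic kinetic resolution), which gives 3S,4S; the (R,R) catalyst would be used if the opposite sense were found.

**Route**

Step 1
Reactants: 1 resorcinol
Product: 2 1,3-bis(MOM-oxy)benzene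
Conditions: MOMCl (2.4 equiv), i-Pr2NEt, CH2Cl2, 0 °C to rt
Reagents that add atoms: chloromethyl methyl ether (MOMCl), COCCl
Why: Williamson-type O-alkylation of both phenols by the reactive α-chloro ether installs the two acetals that direct the metalation of step 2.

Step 2
Reactants: 2 1,3-bis(MOM-oxy)benzene
Product: 4 1,3-bis(MOM-oxy)-2-prenylbenzene, via 2-lithio-1,3-bis(MOM-oxy)benzene 3 (not isolated)
Conditions: n-BuLi, THF, 0 °C to rt; then CuBr·SMe2 (cat.), prenyl bromide, −78 °C to rt
Reagents that add atoms: 1-bromo-3-methylbut-2-ene (prenyl bromide), CC(C)=CCBr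
Why: Directed ortho-metalation removes the C–H between the two acetal oxygens, and copper-mediated SN2 coupling of the aryl metal with the primary allylic bromide should give the linear prenyl arene.

Step 3
Reactants: 4 1,3-bis(MOM-oxy)-2-prenylbenzene
Product: 6 3,5-bis(MOM-oxy)-4-prenylphenol, via arylboronic pinacol ester 5 (not isolated)
Conditions: [Ir(OMe)(cod)]2 (1.5 mol %), 4,4'-di-tert-butyl-2,2'-bipyridine, B2pin2, THF, 70 °C; then aq NaOH, 30 % H2O2, 0 °C
Reagents that add atoms: hydrogen peroxide, OO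
Why: Sterically governed iridium-catalysed C–H borylation should occur at the only ring carbon without an ortho substituent (para to the prenyl group), and oxidation of the C–B bond with basic peroxide gives the phenol while the trisubstituted olefin is left alone.

Step 4
Reactants: 7 3-bromo-4,5-dihydroxybenzaldehyde
Product: 8 3-bromo-5-hydroxy-4-methoxybenzaldehyde
Conditions: MeI (1.05 equiv), Li2CO3, DMF, 40 °C
Reagents that add atoms: iodomethane, CI
Why: Regioselective Williamson methylation, because the weak base deprotonates only the more acidic 4-OH (para to the formyl group and ortho to bromine).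

Step 5
Reactants: 8 3-bromo-5-hydroxy-4-methoxybenzaldehyde
Product: 9 3-bromo-4-methoxy-5-(MOM-oxy)benzaldehyde
Conditions: MOMCl, i-Pr2NEt, CH2Cl2, 0 °C to rt
Reagents that add atoms: chloromethyl methyl ether (MOMCl), COCCl
Why: Acetal protection of the remaining phenol by Williamson-type alkylation, so that all three phenols of the target carry the same group.

Step 6
Reactants: 9 3-bromo-4-methoxy-5-(MOM-oxy)benzaldehyde
Product: 10 4-methoxy-3-(MOM-oxy)-5-prenylbenzaldehyde
Conditions: tributyl(prenyl)stannane, Pd(PPh3)4 (5 mol %), DMF, 90 °C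
Reagents that add atoms: tributyl(3-methylbut-2-en-1-yl)stannane, CCCC[Sn](CCCC)(CCCC)CC=C(C)C
Why: Stille coupling, in which the allyl palladium intermediate equilibrates to the less hindered terminus so that reductive elimination should give the linear prenyl arene, and the allylstannane does not add to the aldehyde without a Lewis acid.

Step 7
Reactants: 10 4-methoxy-3-(MOM-oxy)-5-prenylbenzaldehyde
Product: 11 ethyl (Z)-3-hydroxy-2-[4-methoxy-3-(MOM-oxy)-5-prenylphenyl]prop-2-enoate
Conditions: ethyl diazoacetate, HBF4·OEt2 (10 mol %), CH2Cl2, −78 °C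
Reagents that add atoms: ethyl diazoacetate, CCOC(=O)C=[N+]=[N-]
Why: Acid-catalysed addition of the diazo carbon to the aldehyde followed by 1,2-shift of the electron-rich aryl group with loss of N2 (a Roskamp-type homologation diverted to aryl migration) should give the α-formyl ester as its hydrogen-bonded Z enol.

Step 8
Reactants: 11 ethyl (Z)-3-hydroxy-2-[4-methoxy-3-(MOM-oxy)-5-prenylphenyl]prop-2-enoate
Product: 12 ethyl (±)-3-hydroxy-2-[4-methoxy-3-(MOM-oxy)-5-prenylphenyl]propanoate
Conditions: NaBH4, EtOH, 0 °C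
Reagents that add atoms: none
Why: Borohydride reduction of the aldehyde tautomer gives the primary alcohol (a tropic ester) while the ester is untouched at 0 °C; the product is racemic.

Step 9
Reactants: 12 ethyl (±)-3-hydroxy-2-[4-methoxy-3-(MOM-oxy)-5-prenylphenyl]propanoate; 6 3,5-bis(MOM-oxy)-4-prenylphenol
Product: 13 ethyl (±)-3-[3,5-bis(MOM-oxy)-4-prenylphenoxy]-2-[4-methoxy-3-(MOM-oxy)-5-prenylphenyl]propanoate
Conditions: PPh3, DIAD, THF, 0 °C to rt
Reagents that add atoms: none
Why: Mitsunobu etherification at the primary carbinol joins the two fragments under neutral conditions, and any acrylate formed by elimination should be returned to the same racemic ether by conjugate addition of the phenol.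

Step 10
Reactants: 13 ethyl (±)-3-[3,5-bis(MOM-oxy)-4-prenylphenoxy]-2-[4-methoxy-3-(MOM-oxy)-5-prenylphenyl]propanoate
Product: 14 (±)-3-[3,5-bis(MOM-oxy)-4-prenylphenoxy]-2-[4-methoxy-3-(MOM-oxy)-5-prenylphenyl]propanoic acid
Conditions: Me3SnOH (5 equiv), 1,2-dichloroethane, 80 °C; then cold 0.1 M aq HCl wash
Reagents that add atoms: trimethyltin hydroxide, C[Sn](C)(C)O
Why: Tin hydroxide-mediated acyl substitution cleaves the ester without a free strong base, which avoids β-elimination of the aryloxide from the α-aryl ester enolate.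

Step 11
Reactants: 14 (±)-3-[3,5-bis(MOM-oxy)-4-prenylphenoxy]-2-[4-methoxy-3-(MOM-oxy)-5-prenylphenyl]propanoic acid
Product: 16 (±)-3-[4-methoxy-3-(MOM-oxy)-5-prenylphenyl]-5,7-bis(MOM-oxy)-6-prenylchroman-4-one, via mixed trifluoroacetic anhydride 15 (not isolated)
Conditions: (CF3CO)2O (1.1 equiv), CH2Cl2, −20 to 0 °C; aq NaHCO3 quench
Reagents that add atoms: none
Why: Friedel–Crafts acylation: the acid forms mixed anhydride 15, whose acyl carbon (future C4) is attacked by a ring A carbon ortho to the ether oxygen (future C4a), and loss of the ring proton and of trifluoroacetate gives the aryl ketone. The closest known reaction type is the trifluoroacetic anhydride-mediated cyclisation of 3-aryloxypropanoic acids to chroman-4-ones. Ring C closes in a 6-exo-trig mode, the arene carbon adding to the exocyclic C=O of the acyl donor. No stereocentre is controlled here: C3 is carried as a racemate and stays enolisable, and its configuration is set in step 12. The step needs ortho regioselectivity, which is not an issue because the two ortho carbons of ring A are equivalent and each is activated by three oxygen donors (ortho, ortho, para). It also needs chemoselectivity over ring B, the olefins and the acetals, which the six-membered intramolecular transition state, the low temperature and the absence of any Lewis or mineral acid should secure.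

Step 12
Reactants: 16 (±)-3-[4-methoxy-3-(MOM-oxy)-5-prenylphenyl]-5,7-bis(MOM-oxy)-6-prenylchroman-4-one
Product: 17 (3S,4S)-3-[4-methoxy-3-(MOM-oxy)-5-prenylphenyl]-5,7-bis(MOM-oxy)-6-prenylchroman-4-ol (cis)
Conditions: RuCl[(S,S)-TsDPEN](p-cymene) (2 mol %), HCO2H/Et3N (1:1), EtOAc, 40 °C
Reagents that add atoms: none
Why: Noyori–Ikariya asymmetric transfer hydrogenation with dynamic kinetic resolution: Et3N equilibrates C3 through the enol, the catalyst should deliver hydride to one face of C4 (4S) and only in the enantiomer whose 3-aryl group is anti to the incoming hydride, so both C4 and C3 (cis, 3S) are set by the catalyst.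

Step 13
Reactants: 17 (3S,4S)-3-[4-methoxy-3-(MOM-oxy)-5-prenylphenyl]-5,7-bis(MOM-oxy)-6-prenylchroman-4-ol
Product: 18 (3S)-3-[4-methoxy-3-(MOM-oxy)-5-prenylphenyl]-5,7-bis(MOM-oxy)-6-prenylchroman-4-one
Conditions: Dess–Martin periodinane, NaHCO3, CH2Cl2, 0 °C
Reagents that add atoms: none
Why: Dess–Martin oxidation of the benzylic carbinol under buffered, non-basic conditions restores the C4 ketone without enolising C3, so the 3S centre is retained while the C4 centre is removed.

Step 14
Reactants: 18 (3S)-3-[4-methoxy-3-(MOM-oxy)-5-prenylphenyl]-5,7-bis(MOM-oxy)-6-prenylchroman-4-one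
Product: 19 (3S)-5,7-dihydroxy-3-[3-hydroxy-4-methoxy-5-prenylphenyl]-6-prenylchroman-4-one (CNP0327275.1)
Conditions: ZnBr2, n-PrSH, CH2Cl2, 0 °C, short reaction time
Reagents that add atoms: none
Why: Lewis acid-assisted acetal exchange to the thiol cleaves the three aryl MOM ethers within minutes at 0 °C, a window in which the C3–H and the prenyl olefins should remain untouched.

**Compound list**

1 | resorcinol | Oc1cccc(O)c1 | starting material
2 | 1,3-bis(MOM-oxy)benzene | COCOc1cccc(OCOC)c1 | intermediate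
3 | 2-lithio-1,3-bis(MOM-oxy)benzene | COCOc1cccc(OCOC)c1[Li] | intermediate
4 | 1,3-bis(MOM-oxy)-2-prenylbenzene | COCOc1cccc(OCOC)c1CC=C(C)C | intermediate
5 | 2-[3,5-bis(MOM-oxy)-4-prenylphenyl]-4,4,5,5-tetramethyl-1,3,2-dioxaborolane | COCOc1cc(B2OC(C)(C)C(C)(C)O2)cc(OCOC)c1CC=C(C)C | intermediate
6 | 3,5-bis(MOM-oxy)-4-prenylphenol | COCOc1cc(O)cc(OCOC)c1CC=C(C)C | intermediate
7 | 3-bromo-4,5-dihydroxybenzaldehyde | O=Cc1cc(O)c(O)c(Br)c1 | starting material
8 | 3-bromo-5-hydroxy-4-methoxybenzaldehyde | COc1c(O)cc(C=O)cc1Br | intermediate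
9 | 3-bromo-4-methoxy-5-(MOM-oxy)benzaldehyde | COCOc1cc(C=O)cc(Br)c1OC | intermediate
10 | 4-methoxy-3-(MOM-oxy)-5-prenylbenzaldehyde | COCOc1cc(C=O)cc(CC=C(C)C)c1OC | intermediate
11 | ethyl (Z)-3-hydroxy-2-[4-methoxy-3-(MOM-oxy)-5-prenylphenyl]prop-2-enoate | CCOC(=O)/C(=C\O)c1cc(OCOC)c(OC)c(CC=C(C)C)c1 | intermediate
12 | ethyl (±)-3-hydroxy-2-[4-methoxy-3-(MOM-oxy)-5-prenylphenyl]propanoate | CCOC(=O)C(CO)c1cc(OCOC)c(OC)c(CC=C(C)C)c1 | intermediate
13 | ethyl (±)-3-[3,5-bis(MOM-oxy)-4-prenylphenoxy]-2-[4-methoxy-3-(MOM-oxy)-5-prenylphenyl]propanoate | CCOC(=O)C(COc1cc(OCOC)c(CC=C(C)C)c(OCOC)c1)c1cc(OCOC)c(OC)c(CC=C(C)C)c1 | intermediate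
14 | (±)-3-[3,5-bis(MOM-oxy)-4-prenylphenoxy]-2-[4-methoxy-3-(MOM-oxy)-5-prenylphenyl]propanoic acid | OC(=O)C(COc1cc(OCOC)c(CC=C(C)C)c(OCOC)c1)c1cc(OCOC)c(OC)c(CC=C(C)C)c1 | intermediate
15 | mixed anhydride of 14 with trifluoroacetic acid | O=C(OC(=O)C(F)(F)F)C(COc1cc(OCOC)c(CC=C(C)C)c(OCOC)c1)c1cc(OCOC)c(OC)c(CC=C(C)C)c1 | intermediate
16 | (±)-3-[4-methoxy-3-(MOM-oxy)-5-prenylphenyl]-5,7-bis(MOM-oxy)-6-prenylchroman-4-one | COc1c(OCOC)cc(C2COc3cc(OCOC)c(CC=C(C)C)c(OCOC)c3C2=O)cc1CC=C(C)C | intermediate
17 | (3S,4S)-3-[4-methoxy-3-(MOM-oxy)-5-prenylphenyl]-5,7-bis(MOM-oxy)-6-prenylchroman-4-ol | COc1c(OCOC)cc([C@H]2COc3cc(OCOC)c(CC=C(C)C)c(OCOC)c3[C@H]2O)cc1CC=C(C)C | intermediate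
18 | (3S)-3-[4-methoxy-3-(MOM-oxy)-5-prenylphenyl]-5,7-bis(MOM-oxy)-6-prenylchroman-4-one | COc1c(OCOC)cc([C@H]2COc3cc(OCOC)c(CC=C(C)C)c(OCOC)c3C2=O)cc1CC=C(C)C | intermediate
19 | (3S)-5,7-dihydroxy-3-[3-hydroxy-4-methoxy-5-prenylphenyl]-6-prenylchroman-4-one | COc1c(O)cc([C@H]2COc3cc(O)c(CC=C(C)C)c(O)c3C2=O)cc1CC=C(C)C | target

**Step count and risks**

Total step count: 14. Longest linear sequence: 11 steps (steps 4 to 14, from 7).

Steps most likely to fail:

Step 11 (ring closure). The trifluoroacetic acid set free may cleave the acetals that flank the ring A prenyl group, after which the olefin can be protonated and trapped by the phenol or the arene; ring A may also be trifluoroacetylated before it cyclises. The fallback is acid-free and photochemical; it sets out from 12 and 6 and comes back to the route at 16.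
- Alcohol 12 is dehydrated (MsCl, Et3N, then DBU) to ethyl 2-[4-methoxy-3-(MOM-oxy)-5-prenylphenyl]prop-2-enoate F1.
- LiOH in THF/H2O converts it into 2-[4-methoxy-3-(MOM-oxy)-5-prenylphenyl]prop-2-enoic acid F2.
- Esterification with phenol 6 (DCC, DMAP, CH2Cl2) gives 3,5-bis(MOM-oxy)-4-prenylphenyl 2-[4-methoxy-3-(MOM-oxy)-5-prenylphenyl]prop-2-enoate F3.
- Irradiation (300 nm, MeCN, rt) should trigger a photo-Fries rearrangement. The α,β-unsaturated acyl radical does not lose CO and recombines at a ring carbon ortho to oxygen (para is blocked by the prenyl group), giving 1-[2-hydroxy-4,6-bis(MOM-oxy)-5-prenylphenyl]-2-[4-methoxy-3-(MOM-oxy)-5-prenylphenyl]prop-2-en-1-one F4.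
- F4 should close by 6-endo oxa-Michael addition (NaHCO3 if needed) to 16.

Step 12 (transfer hydrogenation with dynamic kinetic resolution). Hydride transfer to the electron-rich C4 carbonyl, shielded by the peri acetal at O5, may be slow, so that the reduction stalls or fails to keep pace with the epimerisation at C3 and the diastereo- and enantioselectivity erode. The fallback sets C3 by enantioselective protonation; it sets out from 16 and comes back at 18, so that step 13 is not needed.
- Ketone 16 is converted with LiN(SiMe3)2 and Me3SiCl (THF, −78 °C) into 3-[4-methoxy-3-(MOM-oxy)-5-prenylphenyl]-5,7-bis(MOM-oxy)-6-prenyl-4-(trimethylsilyloxy)-2H-chromene F5.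
- F5 is protonated at C3 by phenol in toluene under a chiral BINOL-derived N-triflyl thiophosphoramide catalyst, in the antipode that delivers 3S, to give 18.

Step 14 (acetal cleavage). The Lewis acid may enolise the C3–H during the cleavage and so erode the enantiomeric purity at the last moment. The fallback moves the acetal cleavage in front of the stereo-defining step and ends with a fluoride deprotection; it sets out from 16 and comes back at 19.
- The racemic ketone 16 is deprotected with ZnBr2 and n-PrSH, where racemisation is of no concern, to (±)-5,7-dihydroxy-3-[3-hydroxy-4-methoxy-5-prenylphenyl]-6-prenylchroman-4-one F6.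
- TBSCl and imidazole in DMF give (±)-5,7-bis(tert-butyldimethylsilyloxy)-3-[3-(tert-butyldimethylsilyloxy)-4-methoxy-5-prenylphenyl]-6-prenylchroman-4-one F7.
- The transfer hydrogenation of step 12 should give the (3S,4S)-chroman-4-ol F8.
- Dess–Martin oxidation should give the (3S)-tris(silyl ether) ketone F9.
- HF·pyridine buffered with pyridine (THF, 0 °C) removes the silyl groups under conditions that do not enolise C3 and gives 19.

Further compounds
F1 | step 11 | ethyl 2-[4-methoxy-3-(MOM-oxy)-5-prenylphenyl]prop-2-enoate | CCOC(=O)C(=C)c1cc(OCOC)c(OC)c(CC=C(C)C)c1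
F2 | step 11 | 2-[4-methoxy-3-(MOM-oxy)-5-prenylphenyl]prop-2-enoic acid | OC(=O)C(=C)c1cc(OCOC)c(OC)c(CC=C(C)C)c1
F3 | step 11 | 3,5-bis(MOM-oxy)-4-prenylphenyl 2-[4-methoxy-3-(MOM-oxy)-5-prenylphenyl]prop-2-enoate | C=C(C(=O)Oc1cc(OCOC)c(CC=C(C)C)c(OCOC)c1)c1cc(OCOC)c(OC)c(CC=C(C)C)c1
F4 | step 11 | 1-[2-hydroxy-4,6-bis(MOM-oxy)-5-prenylphenyl]-2-[4-methoxy-3-(MOM-oxy)-5-prenylphenyl]prop-2-en-1-one | C=C(C(=O)c1c(O)cc(OCOC)c(CC=C(C)C)c1OCOC)c1cc(OCOC)c(OC)c(CC=C(C)C)c1
F5 | step 12 | 3-[4-methoxy-3-(MOM-oxy)-5-prenylphenyl]-5,7-bis(MOM-oxy)-6-prenyl-4-(trimethylsilyloxy)-2H-chromene | C[Si](C)(C)OC1=C(c2cc(OCOC)c(OC)c(CC=C(C)C)c2)COc2cc(OCOC)c(CC=C(C)C)c(OCOC)c12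
F6 | step 14 | (±)-5,7-dihydroxy-3-[3-hydroxy-4-methoxy-5-prenylphenyl]-6-prenylchroman-4-one | COc1c(O)cc(C2COc3cc(O)c(CC=C(C)C)c(O)c3C2=O)cc1CC=C(C)C
F7 | step 14 | (±)-5,7-bis(tert-butyldimethylsilyloxy)-3-[3-(tert-butyldimethylsilyloxy)-4-methoxy-5-prenylphenyl]-6-prenylchroman-4-one | COc1c(O[Si](C)(C)C(C)(C)C)cc(C2COc3cc(O[Si](C)(C)C(C)(C)C)c(CC=C(C)C)c(O[Si](C)(C)C(C)(C)C)c3C2=O)cc1CC=C(C)C
F8 | step 14 | (3S,4S)-5,7-bis(tert-butyldimethylsilyloxy)-3-[3-(tert-butyldimethylsilyloxy)-4-methoxy-5-prenylphenyl]-6-prenylchroman-4-ol | COc1c(O[Si](C)(C)C(C)(C)C)cc([C@H]2COc3cc(O[Si](C)(C)C(C)(C)C)c(CC=C(C)C)c(O[Si](C)(C)C(C)(C)C)c3[C@H]2O)cc1CC=C(C)C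
F9 | step 14 | (3S)-5,7-bis(tert-butyldimethylsilyloxy)-3-[3-(tert-butyldimethylsilyloxy)-4-methoxy-5-prenylphenyl]-6-prenylchroman-4-one | COc1c(O[Si](C)(C)C(C)(C)C)cc([C@H]2COc3cc(O[Si](C)(C)C(C)(C)C)c(CC=C(C)C)c(O[Si](C)(C)C(C)(C)C)c3C2=O)cc1CC=C(C)C
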